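The constants are invented; the rest is arithmetic.

Slowness of an addition is what separates these flasks: the charges are equal, and the difference lies in which reagent arrives late.

| setting | maple | elm | ash | larch |
|---|---|---|---|---|
| substrate | 0.50 mM | 0.50 mM | 0.50 mM | 0.50 mM |
| partner | 1.00 mM | 1.00 mM (in portions, 2, over 80 s) | 1.00 mM | 1.00 mM (fed, over 80 s) |
| second reagent | 0.350 mM | 0.350 mM | 0.350 mM (fed, over 80 s) | 0.350 mM |
| third reagent | 1.25 mM | 1.25 mM | 1.25 mM | 1.25 mM |
| time | 1.5 min | 1.5 min | 1.5 min | 1.5 min |
| remark | everything together at the start | first portion at the start, last at 80 s | all else is in the flask from the start; the feed brings no volume worth counting | all else is in the flask from the start; the feed brings no volume worth counting |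

* the flask with the highest share of target in target plus side product A ("all alike" if they lie within 1.5 percentage points) (maple / elm / ash / larch / all alike)
* share of target in target plus side product A at the end, maple
* share of target in target plus side product A at the end, elm
* share of target in target plus side product A at the end, ash
* share of target in target plus side product A at the end, larch

- percent here means substrate units held: one side product B counts as two
- run time (maple): 1.5 min

    substrate + partner → intermediate A (k1 = 30 /M/s)
    substrate + second reagent → side product A (k2 = 40 /M/s)
    third reagent + intermediate B → target (k3 = 140 /M/s)
    substrate + target → side product B (k4 = 56 /M/s)
    second reagent → decomposed reagent (k5 = 0.0032 /s)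
    second reagent + intermediate A → intermediate B (k6 = 150 /M/s)

Second reagent is charged in the smaller amount, 0.350 mM against 0.50 mM of substrate, so its balance is the one to write. With the main steps alone, partner turns substrate into intermediate A at 0.0300 /s, a half-life of 0.39 min. Second reagent takes up intermediate A, third reagent finishes the job, and side product A does not arise.

Now add the second exit, second reagent taking substrate. The split is set by the selectivity factor, the ratio of the two constants, 3.75: how many times more readily second reagent takes one intermediate A than one substrate. At any moment the share going on is the factor times intermediate A, over that same product plus substrate.

In ash the feed lasts 2.40 substrate lifetimes, so its later portions enter a flask already turned over. Averaging the split across the feed, with partner held at its charge, gives 81.0%.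

In maple second reagent meets fresh substrate at once. With second reagent held at its charge, side product A takes 31.8% of the substrate, and if the remaining second reagent goes on, the share is 54.5%. Elm and larch have on average 0.500 mM of partner added during the first stretch; counting that amount, with the consumption of partner left out, the same rough sum gives 31.0% for each.

The rest pulls the other way and stays unreckoned here: at charged substrate, target has a half-life of 0.41 min against substrate, shorter than the run, and second reagent decays with a half-life of 3.6 min. This reckoning picks ash.

The forecast also names ash, with 58% for maple, 44% for elm, 84% for ash and 32% for larch, on the ground that “holding back the partner does the reverse”. For elm it stands higher than the reckoning above.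

The simulation gives ash: maple 57.5%, elm 36.4%, ash 81.1%, larch 26.3%.

At 1.50 min ash holds side product A at 7.82% of the substrate charged and target at 33.6%, and with intermediate A at 35.7% and substrate at 7.98% the factor puts the split at 94.4%. The neighbouring flask is ash with 2.5 mM of partner: the factor stays 3.75, the substrate rate becomes 0.0750 /s, and the same average gives 92.0%. That flask reached 95.9%, with side product A at 2.04%.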